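I started from the constants that the late readings give, and these were the flasks and the questions.

| flask | substrate | catalyst | time |
|---|---|---|---|
| Saturday's | 200 mM | 20.0 mM |  |
| Wednesday's | 80.0 mM | 20.0 mM |  |
| Thursday's | 400 mM | 20.0 mM |  |
| Friday's | 66.0 mM | 10.0 mM | 3.8 h |

| run | time / h | [product] / mM |
|---|---|---|
| Saturday's run | 0.17 | 1.0 |
| Saturday's run | 0.51 | 6.4 |
| Saturday's run | 0.98 | 18.8 |
| Saturday's run | 1.6 | 39.2 |
| Saturday's run | 2.2 | 61.7 |
| Saturday's run | 3.0 | 88.5 |
| Saturday's run | 3.8 | 110.5 |
| Wednesday's run | 0.17 | 0.8 |
| Wednesday's run | 0.51 | 2.5 |
| Wednesday's run | 0.98 | 6.5 |
| Wednesday's run | 1.6 | 16.1 |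
| Wednesday's run | 2.2 | 24.1 |
| Wednesday's run | 3.0 | 34.5 |
| Wednesday's run | 3.8 | 44.4 |
| Thursday's run | 0.17 | 2.6 |
| Thursday's run | 0.51 | 11.6 |
| Thursday's run | 0.98 | 37.1 |
| Thursday's run | 1.6 | 79.2 |
| Thursday's run | 2.2 | 121.1 |
| Thursday's run | 3.0 | 176.5 |
| Thursday's run | 3.8 | 219.5 |

(each reading ± 0.6 mM)

- Overall: substrate -> product, with catalyst as catalyst.
- Constant volume, constant temperature.
- An order is taken over about fifteen percent of the charge, up and down.

- the exponent of [substrate] in the starting rate at the charge of the Saturday's run (at the point where two percent of the substrate have become product) (one fixed amount of product, the same in the runs compared)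
- the Wednesday's run starts with 120 mM less of substrate than the Saturday's run, and with no product. Compared where both hold the same amount of substrate, once fifteen percent of what the Wednesday's run was charged with has turned into product, is the Wednesday's run faster, slower or alike (within a tenth)?
- product in the Friday's run at 3.8 h, as a share of the substrate charged
- which of these the readings show (the catalyst wakes slowly / the product speeds the reaction / a little impurity takes part of the catalyst at once / the product kills the catalyst / nothing beyond the main steps / the substrate pairs with itself)

Saturday's run first. Between 2.2 h and 3.8 h, c(substrate) fell from 138 mM to 89.5 mM. As a first-order decay that is 0.272 /h. Thursday's run, over the same window, gave 0.272 /h, so I took the late decay as first order in substrate.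

That constant is the large part, and the start is the correction. At 3.8 h, the conversion in Saturday's run needed only 2.96 h of first-order running. The difference is the time lost at the start, the induction period: 0.844 h.

Friday's run has 10.0 mM of catalyst against 20.0 mM. I took the constant in proportion, 0.136 /h, and kept the lost time. That gave 33.1 % of its charge at 3.8 h. The proportion stayed an assumption, since Saturday's, Wednesday's and Thursday's runs share one catalyst charge.

The weak link was the lost time, read from one run. If product caused it, it should shift with product. So I reforged it on the other runs. Wednesday's run, with 44.4 mM of product at 3.8 h, gave 0.823 h. Thursday's run, with 219.5 mM, gave 0.874 h. The lost time stayed put, so I read it as a clock.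

Wednesday's run passes the compared substrate level before 1.6 h. Saturday's run still holds more than that level at 3.8 h. So Wednesday's catalyst has had less time there, and I expected it to be slower.

The forecast, which is not my reckoning, gave 0.6, slower, 33 % and the catalyst wakes slowly, on the ground that “it follows the clock, not product”.

The simulation gave 0.58, slower, 33.1 % and the catalyst wakes slowly, from these steps:

    active catalyst + substrate → product + active catalyst (14.76 /M/h)
    catalyst → active catalyst (0.8964 /h)

The fit with the main steps alone had put Friday's run at 28.5 %. For Wednesday's run, the lost time plus ln(2) over the constant gives 3.39 h, and that run reached half its charge at 3.41 h.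

Readings and results are simulated for an exercise; the scatter is artificial.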